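The dihydropyran ring of the cyclopenta[c]pyran is unravelled to a cis-fused bicyclo[3.2.0]heptane in which C1 and C4 are still joined. That bond is special: C1 carries the 4-hydroxy-5-methylcoumarin-3-yl group, which stabilises positive charge, and C4 is alpha to the C3 carbonyl of an α-keto ester. A Lewis acid should therefore break C1–C4 and let the enolate oxygen on C3 capture C1, which makes the O2–C1 bond, turns the four-membered ring into the six-membered enol ether and sets C1 in a single operation. The precursor, a 7-coumarinyl-6-(methoxyoxalyl)bicyclo[3.2.0]heptane, comes from an intramolecular [2+2] photocycloaddition that fixes the cis C4a–C7a fusion relative to the C7 methyl group of (S)-β-citronellene.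

Key step: step 12

Remarks on the chemistry (assumptions)
- Numbering: cyclopenta[c]pyran numbering (C1, O2, C3, C4, C4a, C5, C6, C7, C7a) is used for the target and the dihydropyrans. The cyclobutanes use bicyclo[3.2.0]heptane numbering, in which C1, C2, C5, C6 and C7 become C7a, C7, C4a, C4 and C1.
- The target reads as (1R,4aS,7S,7aR): H-4a, H-7a, the C7 methyl group and the coumarin at C1 lie on one face of the cis-fused bicycle. The cyclobutane precursor and the ester product of the key step carry the same C4a, C7 and C7a configuration, so no descriptor had to be changed.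
- The C7 stereocentre is taken from (S)-β-citronellene, assumed to be commercially available as the single enantiomer. Its vinyl group already holds C7a at the alkene oxidation level, and C1 enters from a vinylboronate.
- Ozonolysis is done on the citronellene, before the electron-rich alkenylcoumarin exists, because ozone would not spare that alkene.
- The enone is made by Wittig olefination. An aldol condensation of a 2-oxobutanoate is avoided because such aldol adducts lactonise to isotetronic acids.
- A free 4-hydroxycoumarin is never condensed with an aldehyde, because the 3-alkylidenechromane-2,4-diones formed add a second coumarin or cyclise onto a remote alkene.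
- The 4-OH is carried as a benzyl ether from step 3 to step 11 and is free in the key step. Only the free hydroxyl allows the opened intermediate to exist as a neutral alkylidenechromanedione.
- The cycloadduct of step 10 may contain C6/C7 epimers. They are carried on, since both centres are erased or reset in step 12.

Step 1
Reactants: 1 1-(2-hydroxy-6-methylphenyl)ethanone
Product: 2 4-hydroxy-5-methyl-2H-chromen-2-one
Conditions: NaH (3.5 equiv), (EtO)2CO, toluene, 110 °C; then aq. HCl
Reagents that add atoms: diethyl carbonate, CCOC(=O)OCC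
Why: Claisen-type C-acylation of the ketone enolate by diethyl carbonate followed by lactonisation onto the phenoxide is the standard route from 2-hydroxyacetophenones to 4-hydroxycoumarins, the ring methyl group ends up at C5 and no stereocentre is formed.

Step 2
Reactants: 2 4-hydroxy-5-methyl-2H-chromen-2-one
Product: 3 3-bromo-4-hydroxy-5-methyl-2H-chromen-2-one
Conditions: NBS (1.05 equiv), MeCN, rt, dark
Reagents that add atoms: N-bromosuccinimide, O=C1CCC(=O)N1Br
Why: Electrophilic bromination takes place at C3, the nucleophilic α-carbon of the vinylogous acid, which is far more reactive than the benzo ring.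

Step 3
Reactants: 3 3-bromo-4-hydroxy-5-methyl-2H-chromen-2-one
Product: 4 4-(benzyloxy)-3-bromo-5-methyl-2H-chromen-2-one
Conditions: BnBr, K2CO3, DMF, 50 °C
Reagents that add atoms: benzyl bromide, BrCc1ccccc1
Why: Williamson O-alkylation of the vinylogous acid, in which the C3 bromine blocks C-benzylation and the 4-alkoxycoumarin is the expected main O-regioisomer (any 2-benzyloxychromone would be removed by chromatography).

Step 4
Reactants: 5 (S)-β-citronellene, (3S)-3,7-dimethylocta-1,6-diene
Product: 8 (4S)-4-methylhex-5-en-1-ol, via ozonide 6 (not isolated), via (4S)-4-methylhex-5-enal 7 (not isolated)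
Conditions: O3, CH2Cl2, −78 °C (Sudan Red 7B end-point); then NaBH4 (excess), MeOH, −78 °C → rt
Reagents that add atoms: ozone, [O-][O+]=O
Why: Ozonolysis with reductive work-up, in which electrophilic ozone should consume the trisubstituted alkene well before the vinyl group, NaBH4 reduces the ozonide through the aldehyde to the primary alcohol, and the stereocentre is not touched.

Step 5
Reactants: 8 (4S)-4-methylhex-5-en-1-ol
Product: 9 (4S,5E)-4-methyl-6-(4,4,5,5-tetramethyl-1,3,2-dioxaborolan-2-yl)hex-5-en-1-ol
Conditions: vinyl-Bpin (3 equiv), second-generation Hoveyda–Grubbs catalyst RuCl2(H2IMes)(=CH–C6H4–2-OiPr) (5 mol%), 1,4-benzoquinone (10 mol%), CH2Cl2, 40 °C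
Reagents that add atoms: 4,4,5,5-tetramethyl-2-vinyl-1,3,2-dioxaborolane, C=CB1OC(C)(C)C(C)(C)O1
Why: Olefin cross-metathesis of a terminal alkene with vinyl pinacolboronate should give the (E)-alkenylboronate under thermodynamic control, with benzoquinone suppressing ruthenium hydride isomerisation that could reach the allylic stereocentre.

Step 6
Reactants: 9 (4S,5E)-4-methyl-6-(4,4,5,5-tetramethyl-1,3,2-dioxaborolan-2-yl)hex-5-en-1-ol, 4 4-(benzyloxy)-3-bromo-5-methyl-2H-chromen-2-one
Product: 10 4-(benzyloxy)-3-[(1E,3S)-6-hydroxy-3-methylhex-1-en-1-yl]-5-methyl-2H-chromen-2-one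
Conditions: Pd(dppf)Cl2 (5 mol%), K3PO4, 1,4-dioxane/H2O, 80 °C
Reagents that add atoms: none
Why: Suzuki–Miyaura coupling of the activated C3–Br bond of the 4-alkoxycoumarin (an α-bromo enone-type vinyl bromide) with the alkenylboronate proceeds with retention of the E geometry and tolerates the free alcohol.

Step 7
Reactants: 10 4-(benzyloxy)-3-[(1E,3S)-6-hydroxy-3-methylhex-1-en-1-yl]-5-methyl-2H-chromen-2-one
Product: 11 (4S,5E)-6-[4-(benzyloxy)-5-methyl-2-oxo-2H-chromen-3-yl]-4-methylhex-5-enal
Conditions: Dess–Martin periodinane, CH2Cl2, rt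
Reagents that add atoms: none
Why: Dess–Martin oxidation of the primary alcohol to the aldehyde is mild and nearly neutral, and the stereocentre is γ to the new carbonyl and therefore cannot epimerise.

Step 8
Reactants: 12 ethyltriphenylphosphonium bromide, 13 dimethyl oxalate
Product: 15 methyl 2-oxo-3-(triphenylphosphoranylidene)butanoate, via ethylidenetriphenylphosphorane 14 (not isolated)
Conditions: n-BuLi, THF, 0 °C; then (CO2Me)2, −78 °C → rt
Reagents that add atoms: none
Why: Acylation of a non-stabilised phosphorus ylide by a reactive ester, in which the methoxide released deprotonates the acylphosphonium salt to give the stabilised acyl ylide.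

Step 9
Reactants: 11 (4S,5E)-6-[4-(benzyloxy)-5-methyl-2-oxo-2H-chromen-3-yl]-4-methylhex-5-enal, 15 methyl 2-oxo-3-(triphenylphosphoranylidene)butanoate
Product: 16 methyl (3E,7S,8E)-9-[4-(benzyloxy)-5-methyl-2-oxo-2H-chromen-3-yl]-3,7-dimethyl-2-oxonona-3,8-dienoate
Conditions: toluene, 80 °C
Reagents that add atoms: none
Why: Wittig olefination of an unhindered aldehyde with a stabilised acyl ylide should give the trisubstituted (E)-enone, with the acyl group trans to the chain, under neutral conditions that leave the α-keto ester and the benzyl ether intact.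

Step 10
Reactants: 16 methyl (3E,7S,8E)-9-[4-(benzyloxy)-5-methyl-2-oxo-2H-chromen-3-yl]-3,7-dimethyl-2-oxonona-3,8-dienoate
Product: 17 methyl 2-[(1R,2S,5S,6R,7S)-7-[4-(benzyloxy)-5-methyl-2-oxo-2H-chromen-3-yl]-2,6-dimethylbicyclo[3.2.0]heptan-6-yl]-2-oxoacetate
Conditions: [Ir{dF(CF3)ppy}2(dtbbpy)]PF6 (1 mol%), degassed MeCN (0.01 M), 450 nm LEDs, rt
Reagents that add atoms: none
Why: Sensitised intramolecular [2+2] photocycloaddition of a 1,6-diene, in which triplet energy transfer to the styrene-like alkenylcoumarin should trigger 5-exo bond formation to the enone β-carbon and then closure of the 1,4-diradical; the bicyclo[3.2.0]heptane can only be cis-fused, the C2 methyl group should sit pseudo-equatorial in the five-membered transition state and so end up on the convex face, which sets C1 and C5 relative to C2, and C6 and C7 follow the E,E geometry but need not be controlled.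

Step 11
Reactants: 17 methyl 2-[(1R,2S,5S,6R,7S)-7-[4-(benzyloxy)-5-methyl-2-oxo-2H-chromen-3-yl]-2,6-dimethylbicyclo[3.2.0]heptan-6-yl]-2-oxoacetate
Product: 18 methyl 2-[(1R,2S,5S,6R,7S)-7-(4-hydroxy-5-methyl-2-oxo-2H-chromen-3-yl)-2,6-dimethylbicyclo[3.2.0]heptan-6-yl]-2-oxoacetate
Conditions: H2 (1 atm), Pd/C (10%), EtOAc, rt, short contact time
Reagents that add atoms: none
Why: Hydrogenolysis of the benzyl vinylogous ester is fast on Pd/C, whereas the ketone is neopentyl-type hindered and the coumarin C3=C4 bond is tetrasubstituted, so only the O-benzyl bond should be cleaved and no stereocentre is touched.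

Step 12
Reactants: 18 methyl 2-[(1R,2S,5S,6R,7S)-7-(4-hydroxy-5-methyl-2-oxo-2H-chromen-3-yl)-2,6-dimethylbicyclo[3.2.0]heptan-6-yl]-2-oxoacetate
Product: 20 methyl (1R,4aS,7S,7aR)-1-(4-hydroxy-5-methyl-2-oxo-2H-chromen-3-yl)-4,7-dimethyl-1,4a,5,6,7,7a-hexahydrocyclopenta[c]pyran-3-carboxylate, via ring-opened alkylidenechromanedione enol 19 (not isolated)
Conditions: Sc(OTf)3 (10 mol%), 1,2-dichloroethane, 0 °C → 40 °C
Reagents that add atoms: none
Why: Proposed new method: Sc(OTf)3 should bind the 1,2-dicarbonyl unit and so polarise the C6–C7 bond of the cyclobutane (the future C4–C1 bond), which then breaks heterolytically into a scandium enolate and a cation held by the 4-hydroxycoumarin-3-yl group, a pair that corresponds after proton transfer to the neutral enol and 3-alkylidenechromane-2,4-dione 19. The enol oxygen on C3 then adds to the electrophilic carbon in a 6-(enolendo)-exo-trig closure that forms the O2–C1 bond and the dihydropyran ring, with the strain of the four-membered ring (about 26 kcal/mol) as driving force. The closest known reaction types are the Cloke–Wilson rearrangement of donor–acceptor cyclopropyl ketones to dihydrofurans and the Lewis-acid isomerisation of alkoxy-substituted cyclobutyl ketones to dihydropyrans; an aryl-type donor on a cyclobutane has not been used in this way. C1 is the only new stereocentre and is controlled by the neighbouring C7a centre of the cis-fused cyclopentane: the coumarin should take the convex face, cis to H-7a and pseudo-equatorial, and because the C1–O2 bond can ionise again under the same catalyst the more stable epimer should accumulate. The step needs cleavage of this one cyclobutane bond and capture through oxygen and not through carbon: only C6–C7 is flanked by both a donor and an acceptor, and capture through carbon merely rebuilds the strained ring reversibly. C4a, C7 and C7a are not touched, and the C6 and C7 configurations of 18 are erased, so epimers at these centres converge.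

Step 13
Reactants: 20 methyl (1R,4aS,7S,7aR)-1-(4-hydroxy-5-methyl-2-oxo-2H-chromen-3-yl)-4,7-dimethyl-1,4a,5,6,7,7a-hexahydrocyclopenta[c]pyran-3-carboxylate
Product: 21 (1R,4aS,7S,7aR)-1-(4-hydroxy-5-methyl-2-oxo-2H-chromen-3-yl)-N-methoxy-N,4,7-trimethyl-1,4a,5,6,7,7a-hexahydrocyclopenta[c]pyran-3-carboxamide
Conditions: MeNHOMe·HCl (3 equiv), iPrMgCl (7 equiv), THF, −20 °C → 0 °C; then aq. NH4Cl
Reagents that add atoms: N,O-dimethylhydroxylamine hydrochloride, CNOC.Cl
Why: Weinreb amide formation by aminolysis of the methyl ester with the chloromagnesium amide of N,O-dimethylhydroxylamine, in which the acidic 4-OH is merely deprotonated, which also deactivates the lactone, and no stereocentre is involved.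

Step 14
Reactants: 21 (1R,4aS,7S,7aR)-1-(4-hydroxy-5-methyl-2-oxo-2H-chromen-3-yl)-N-methoxy-N,4,7-trimethyl-1,4a,5,6,7,7a-hexahydrocyclopenta[c]pyran-3-carboxamide, 22 2-methylprop-1-enylmagnesium bromide
Product: 23 4-hydroxy-5-methyl-3-[(1R,4aS,7S,7aR)-4,7-dimethyl-3-(3-methylbut-2-enoyl)-1,4a,5,6,7,7a-hexahydrocyclopenta[c]pyran-1-yl]-2H-chromen-2-one
Conditions: 22 (3 equiv), THF, −40 °C → 0 °C; then aq. NH4Cl
Reagents that add atoms: none
Why: Weinreb ketone synthesis, in which the first equivalent of the Grignard reagent turns the 4-OH into its magnesium salt and so shields the lactone, and the next adds to the amide to give a chelated tetrahedral intermediate that releases the dienone only on work-up, so over-addition and conjugate addition are avoided.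

Compound list
1 | 1-(2-hydroxy-6-methylphenyl)ethanone | CC(=O)c1c(C)cccc1O | starting material
2 | 4-hydroxy-5-methyl-2H-chromen-2-one | Cc1cccc2oc(=O)cc(O)c12 | intermediate
3 | 3-bromo-4-hydroxy-5-methyl-2H-chromen-2-one | Cc1cccc2oc(=O)c(Br)c(O)c12 | intermediate
4 | 4-(benzyloxy)-3-bromo-5-methyl-2H-chromen-2-one | Cc1cccc2oc(=O)c(Br)c(OCc3ccccc3)c12 | intermediate
5 | (S)-β-citronellene, (3S)-3,7-dimethylocta-1,6-diene | C=C[C@@H](C)CCC=C(C)C | starting material
6 | ozonide, 3,3-dimethyl-5-[(3S)-3-methylpent-4-en-1-yl]-1,2,4-trioxolane | CC1(C)OOC(CC[C@H](C)C=C)O1 | intermediate (not isolated)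
7 | (4S)-4-methylhex-5-enal | O=CCC[C@H](C)C=C | intermediate (not isolated)
8 | (4S)-4-methylhex-5-en-1-ol | OCCC[C@H](C)C=C | intermediate
9 | (4S,5E)-4-methyl-6-(4,4,5,5-tetramethyl-1,3,2-dioxaborolan-2-yl)hex-5-en-1-ol | OCCC[C@H](C)/C=C/B1OC(C)(C)C(C)(C)O1 | intermediate
10 | 4-(benzyloxy)-3-[(1E,3S)-6-hydroxy-3-methylhex-1-en-1-yl]-5-methyl-2H-chromen-2-one | OCCC[C@H](C)/C=C/c1c(OCc2ccccc2)c2c(C)cccc2oc1=O | intermediate
11 | (4S,5E)-6-[4-(benzyloxy)-5-methyl-2-oxo-2H-chromen-3-yl]-4-methylhex-5-enal | O=CCC[C@H](C)/C=C/c1c(OCc2ccccc2)c2c(C)cccc2oc1=O | intermediate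
12 | ethyltriphenylphosphonium bromide | CC[P+](c1ccccc1)(c1ccccc1)c1ccccc1.[Br-] | starting material
13 | dimethyl oxalate | COC(=O)C(=O)OC | starting material
14 | ethylidenetriphenylphosphorane | CC=P(c1ccccc1)(c1ccccc1)c1ccccc1 | intermediate (not isolated)
15 | methyl 2-oxo-3-(triphenylphosphoranylidene)butanoate | COC(=O)C(=O)C(C)=P(c1ccccc1)(c1ccccc1)c1ccccc1 | intermediate
16 | methyl (3E,7S,8E)-9-[4-(benzyloxy)-5-methyl-2-oxo-2H-chromen-3-yl]-3,7-dimethyl-2-oxonona-3,8-dienoate | COC(=O)C(=O)/C(C)=C/CC[C@H](C)/C=C/c1c(OCc2ccccc2)c2c(C)cccc2oc1=O | intermediate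
17 | methyl 2-[(1R,2S,5S,6R,7S)-7-[4-(benzyloxy)-5-methyl-2-oxo-2H-chromen-3-yl]-2,6-dimethylbicyclo[3.2.0]heptan-6-yl]-2-oxoacetate | COC(=O)C(=O)[C@]1(C)[C@H]2CC[C@H](C)[C@H]2[C@@H]1c1c(OCc2ccccc2)c2c(C)cccc2oc1=O | intermediate
18 | methyl 2-[(1R,2S,5S,6R,7S)-7-(4-hydroxy-5-methyl-2-oxo-2H-chromen-3-yl)-2,6-dimethylbicyclo[3.2.0]heptan-6-yl]-2-oxoacetate | COC(=O)C(=O)[C@]1(C)[C@H]2CC[C@H](C)[C@H]2[C@@H]1c1c(O)c2c(C)cccc2oc1=O | intermediate (key-step precursor)
19 | methyl 2-hydroxy-3-[(1S,2S,3S)-3-methyl-2-[(5-methyl-2,4-dioxochroman-3-ylidene)methyl]cyclopentyl]but-2-enoate (neutral tautomer of the ring-opened zwitterion) | COC(=O)C(O)=C(C)[C@H]1CC[C@H](C)[C@H]1C=C1C(=O)Oc2cccc(C)c2C1=O | intermediate (not isolated)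
20 | methyl (1R,4aS,7S,7aR)-1-(4-hydroxy-5-methyl-2-oxo-2H-chromen-3-yl)-4,7-dimethyl-1,4a,5,6,7,7a-hexahydrocyclopenta[c]pyran-3-carboxylate | COC(=O)C1=C(C)[C@H]2CC[C@H](C)[C@H]2[C@H](c2c(O)c3c(C)cccc3oc2=O)O1 | intermediate (key-step product)
21 | (1R,4aS,7S,7aR)-1-(4-hydroxy-5-methyl-2-oxo-2H-chromen-3-yl)-N-methoxy-N,4,7-trimethyl-1,4a,5,6,7,7a-hexahydrocyclopenta[c]pyran-3-carboxamide | CON(C)C(=O)C1=C(C)[C@H]2CC[C@H](C)[C@H]2[C@H](c2c(O)c3c(C)cccc3oc2=O)O1 | intermediate
22 | 2-methylprop-1-enylmagnesium bromide | CC(C)=C[Mg]Br | starting material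
23 | 4-hydroxy-5-methyl-3-[(1R,4aS,7S,7aR)-4,7-dimethyl-3-(3-methylbut-2-enoyl)-1,4a,5,6,7,7a-hexahydrocyclopenta[c]pyran-1-yl]-2H-chromen-2-one | CC(C)=CC(=O)C1=C(C)[C@H]2CC[C@H](C)[C@H]2[C@H](c2c(O)c3c(C)cccc3oc2=O)O1 | target

Total step count: 14.
Longest linear sequence: 11 steps (steps 1, 2, 3, 6, 7, 9, 10, 11, 12, 13, 14, from compound 1); the branch from 5 has 10 steps.

Steps most likely to fail

Step 12 (ring expansion). The opened cation may lose the C7a proton faster than the enol oxygen closes. That elimination would give a 3-alkenyl-4-hydroxycoumarin and destroy the C7a centre. Alternatively, the cyclobutane may not ionise under conditions the product tolerates, or the C1 epimers may fail to equilibrate. The fallback gives up the cyclobutane and uses known chemistry. It sets out from diene 16, which would be cyclised in an intramolecular inverse-electron-demand hetero-Diels–Alder reaction (Cu(OTf)2 10 mol%, CH2Cl2, 0 °C → rt, or toluene at 110 °C). The 2-oxo-3-enoate acts as the 1-oxadiene and the (E)-alkenylcoumarin as the dienophile. The three-atom tether favours the cis-fused bicycle, and the E alkene places the coumarin cis to H-7a. This should give methyl (1R,4aS,7S,7aR)-1-[4-(benzyloxy)-5-methyl-2-oxo-2H-chromen-3-yl]-4,7-dimethyl-1,4a,5,6,7,7a-hexahydrocyclopenta[c]pyran-3-carboxylate F1. Debenzylation with BCl3 and pentamethylbenzene (CH2Cl2, −78 °C) would then return the route at compound 20.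

Step 10 (photocycloaddition). The excited state may be diverted into carbonyl photochemistry of the α-keto ester (oxetane formation, hydrogen abstraction). Energy may also be lost in E/Z isomerisation without ring closure, or the five-membered ring may form with poor facial selectivity relative to the C7 methyl group. The fallback removes the carbonyl chromophore before the cycloaddition. Setting out from 16, Luche reduction (NaBH4, CeCl3·7H2O, MeOH, −78 °C) would give methyl (3E,7S,8E)-9-[4-(benzyloxy)-5-methyl-2-oxo-2H-chromen-3-yl]-2-hydroxy-3,7-dimethylnona-3,8-dienoate F2 as a mixture of carbinol epimers. The same sensitised irradiation then becomes a plain styrene-type alkene–alkene [2+2] cycloaddition and should give methyl 2-[(1R,2S,5S,6R,7S)-7-[4-(benzyloxy)-5-methyl-2-oxo-2H-chromen-3-yl]-2,6-dimethylbicyclo[3.2.0]heptan-6-yl]-2-hydroxyacetate F3. Dess–Martin oxidation of the secondary alcohol returns the route at compound 17.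

Step 9 (Wittig olefination). The doubly stabilised, α-branched ylide may react slowly. Forcing temperatures could let the product diene begin to cyclise thermally or let the aldehyde self-condense. The fallback builds the enone by aldol addition and elimination at low temperature. Methyl 2-oxobutanoate (commercial) would be silylated (TMSCl, Et3N) to methyl (2Z)-2-[(trimethylsilyl)oxy]but-2-enoate F4. A Mukaiyama aldol addition of F4 to aldehyde 11 (BF3·OEt2, CH2Cl2, −78 °C) should give methyl (7S,8E)-9-[4-(benzyloxy)-5-methyl-2-oxo-2H-chromen-3-yl]-4-hydroxy-3,7-dimethyl-2-oxonon-8-enoate F5. This is mesylated at once (MsCl, Et3N, 0 °C), before it can lactonise, to methyl (7S,8E)-9-[4-(benzyloxy)-5-methyl-2-oxo-2H-chromen-3-yl]-3,7-dimethyl-4-(methylsulfonyloxy)-2-oxonon-8-enoate F6. F6 eliminates in the same flask to the conjugated (E)-enone and returns the route at compound 16.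

Further compounds
F1 | step 12 | methyl (1R,4aS,7S,7aR)-1-[4-(benzyloxy)-5-methyl-2-oxo-2H-chromen-3-yl]-4,7-dimethyl-1,4a,5,6,7,7a-hexahydrocyclopenta[c]pyran-3-carboxylate | COC(=O)C1=C(C)[C@H]2CC[C@H](C)[C@H]2[C@H](c2c(OCc3ccccc3)c3c(C)cccc3oc2=O)O1
F2 | step 10 | methyl (3E,7S,8E)-9-[4-(benzyloxy)-5-methyl-2-oxo-2H-chromen-3-yl]-2-hydroxy-3,7-dimethylnona-3,8-dienoate | COC(=O)C(O)/C(C)=C/CC[C@H](C)/C=C/c1c(OCc2ccccc2)c2c(C)cccc2oc1=O
F3 | step 10 | methyl 2-[(1R,2S,5S,6R,7S)-7-[4-(benzyloxy)-5-methyl-2-oxo-2H-chromen-3-yl]-2,6-dimethylbicyclo[3.2.0]heptan-6-yl]-2-hydroxyacetate | COC(=O)C(O)[C@]1(C)[C@H]2CC[C@H](C)[C@H]2[C@@H]1c1c(OCc2ccccc2)c2c(C)cccc2oc1=O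
F4 | step 9 | methyl (2Z)-2-[(trimethylsilyl)oxy]but-2-enoate | C/C=C(\O[Si](C)(C)C)C(=O)OC
F5 | step 9 | methyl (7S,8E)-9-[4-(benzyloxy)-5-methyl-2-oxo-2H-chromen-3-yl]-4-hydroxy-3,7-dimethyl-2-oxonon-8-enoate | COC(=O)C(=O)C(C)C(O)CC[C@H](C)/C=C/c1c(OCc2ccccc2)c2c(C)cccc2oc1=O
F6 | step 9 | methyl (7S,8E)-9-[4-(benzyloxy)-5-methyl-2-oxo-2H-chromen-3-yl]-3,7-dimethyl-4-(methylsulfonyloxy)-2-oxonon-8-enoate | COC(=O)C(=O)C(C)C(OS(C)(=O)=O)CC[C@H](C)/C=C/c1c(OCc2ccccc2)c2c(C)cccc2oc1=O
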